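**Retrosynthetic overview**
- The strategy rests on C5 of the oxane ring (O1, C2 aryl, C3 cinnamyl, C4, C5, C6). C5 is a methine bonded to three unlike carbons: C4, C6 and the exocyclic carbinol carbon C7, which bears OH. This array is what remains when a boronic ester is lengthened carbon by carbon (C4 → C5 → C7) and the last C–B bond becomes C–OH.
- The oxane is the only ring and is closed late, in step 19. The O1–C6 bond forms by attack of the C2 alkoxide on a C6 tosylate while the phenols are still silylated; fluoride is used only afterwards.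
- C7–OH and C6–OH come from C7–B and C6–Si by peroxide oxidation. C5–C7 and C7–aryl come from a second LiCHCl2 insertion followed by an aryl Grignard reagent.
- C4–C5 and C5–C6 come from C4 boronic ester 20 of (R,R)-1,2-dicyclohexylethanediol, LiCHCl2 and silylmethyl Grignard reagent 22.
- Compound 20 comes from an Evans syn-aldol (C2, C3) between a Heck-derived 5-arylpentenoyl imide and the silylated aldehyde, followed by reduction, iodination and borylation.

Key step: step 11

Remark: open-chain intermediates carry the ring numbering of the target (C2–C6, C7 = carbinol carbon). It is assumed that (R,R)-1,2-dicyclohexylethanediol, like other C2-symmetric (R,R)-1,2-diols, directs LiCHCl2 insertion to the (S)-α-chloro boronic ester.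

Step 1
Reactants: 1 4-iodophenol
Product: 2 (4-iodophenoxy)triisopropylsilane
Conditions: TIPSCl, imidazole, DMF, rt
Reagents that add atoms: chlorotriisopropylsilane, CC(C)[Si](Cl)(C(C)C)C(C)C
Why: Imidazole-promoted O-silylation of a phenol is routine, and the bulky triisopropylsilyl group is chosen because this ether must outlast amine base at 80 °C, organolithium and Grignard reagents and basic peroxide later on.

Step 2
Reactants: 2 (4-iodophenoxy)triisopropylsilane; 3 pent-4-enoic acid
Product: 4 (E)-5-[4-(triisopropylsilyloxy)phenyl]pent-4-enoic acid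
Conditions: Pd(OAc)2 (3 mol %), P(o-tol)3 (9 mol %), Et3N (3 equiv), MeCN, 80 °C; aq citric acid work-up
Reagents that add atoms: none
Why: Heck arylation, in which zerovalent palladium formed from Pd(OAc)2 inserts into the C–I bond, the aryl group adds to the unsubstituted alkene carbon, and syn β-hydride elimination toward the benzylic hydrogen should give the conjugated E-alkene that is kept to the end.

Step 3
Reactants: 4 (E)-5-[4-(triisopropylsilyloxy)phenyl]pent-4-enoic acid; 5 (R)-4-benzyloxazolidin-2-one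
Product: 7 N-(5-arylpent-4-enoyl)oxazolidinone, via mixed pivalic anhydride 6 (not isolated)
Conditions: PivCl, Et3N, THF, −20 °C; then LiCl, 5, −20 °C to rt
Reagents that add atoms: none
Why: N-Acylation of an oxazolidinone through a mixed pivalic anhydride, in which the LiCl/Et3N pair makes the carbamate nitrogen nucleophilic enough without strong base and it attacks the less hindered carbonyl of 6.

Step 4
Reactants: 8 4-hydroxybenzaldehyde
Product: 9 4-(triisopropylsilyloxy)benzaldehyde
Conditions: TIPSCl, imidazole, DMF, rt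
Reagents that add atoms: chlorotriisopropylsilane, CC(C)[Si](Cl)(C(C)C)C(C)C
Why: The same routine phenol silylation as in step 1 removes the acidic proton that would quench the boron enolate.

Step 5
Reactants: 7 N-(5-arylpent-4-enoyl)oxazolidinone; 9 4-(triisopropylsilyloxy)benzaldehyde
Product: 12 syn-aldol imide (C2-R,C3-R), via Z-boron enolate 10 (not isolated), via boron aldolate 11 (not isolated)
Conditions: Bu2BOTf, Et3N, CH2Cl2, −78 to 0 °C; 9, −78 to 0 °C; pH 7 buffer, MeOH, 30% H2O2, 0 °C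
Reagents that add atoms: none
Why: Evans syn-aldol reaction, in which soft enolisation gives the Z-boron enolate 10 and this adds to 9 through a closed chair transition state on the face turned away from the benzyl group of the (R)-auxiliary, so that C3 and C2 are set together in the syn relation that becomes the cis-2,3 relation of the ring.

Step 6
Reactants: 12 syn-aldol imide
Product: 13 C2 triethylsilyl ether of the aldol imide (C2-R,C3-R)
Conditions: TESOTf, 2,6-lutidine, CH2Cl2, −78 to 0 °C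
Reagents that add atoms: triethylsilyl triflate, CC[Si](CC)(CC)OS(=O)(=O)C(F)(F)F
Why: Silylation with a silyl triflate and a hindered pyridine is fast at low temperature and free of retro-aldol cleavage, and triethylsilyl is chosen because weak acid can later remove it while every other silyl ether stays.

Step 7
Reactants: 13 C2 triethylsilyl ether of the aldol imide
Product: 14 C4 alcohol (C2-R,C3-S)
Conditions: LiBH4, H2O (1 equiv), Et2O, 0 °C
Reagents that add atoms: none
Why: Reductive removal of the auxiliary with LiBH4 attacks the exocyclic imide carbonyl and takes it to the primary alcohol faster than any carbonyl intermediate can enolise, so C3 keeps its arrangement (the descriptor changes only through priorities).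

Step 8
Reactants: 14 C4 alcohol
Product: 15 C4 iodide (C2-R,C3-R)
Conditions: PPh3, I2, imidazole (premixed), CH2Cl2, 0 °C to rt
Reagents that add atoms: iodine, [I][I]
Why: Appel-type iodination, in which the preformed phosphonium iodide activates the only free hydroxyl and iodide displaces it by SN2 at the non-stereogenic C4, with no free iodine left to touch the styrene.

Step 9
Reactants: 15 C4 iodide; 16 (1R,2R)-1,2-dicyclohexylethane-1,2-diol
Product: 20 C4 boronic ester (C2-R,C3-R), via alkyllithium 17 (not isolated), via lithium triisopropoxyborate 18 (not isolated), via boronic acid 19 (not isolated)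
Conditions: t-BuLi (2.1 equiv), Et2O/pentane, −78 °C; B(OiPr)3, −78 °C to rt; sat. aq NH4Cl; then 16, MgSO4, Et2O, rt
Reagents that add atoms: triisopropyl borate, CC(C)OB(OC(C)C)OC(C)C
Why: Lithium–iodine exchange outruns every other reaction of t-BuLi at −78 °C in this weakly polar medium, where oxygen-to-carbon silyl migration in the γ-silyloxy alkyllithium 17 is slow, after which the borate traps 17 and the hindered diol condenses with 19 to a hydrolytically robust five-membered ester without touching C3.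

Step 10
Reactants: 21 (chloromethyl)isopropoxydimethylsilane
Product: 22 (isopropoxydimethylsilyl)methylmagnesium chloride
Conditions: Mg turnings, cat. BrCH2CH2Br, THF, rt to 45 °C
Reagents that add atoms: magnesium, [Mg]
Why: Grignard formation from a primary chloride, in which the branched isopropoxy group shields silicon so that the reagent does not condense with itself.

Step 11
Reactants: 20 C4 boronic ester; 22 (isopropoxydimethylsilyl)methylmagnesium chloride
Product: 26 C5 boronic ester (C2-R,C3-R,C5-R), via dichloromethyl borate 23 (not isolated), via (S)-α-chloro boronic ester 24 (not isolated), via silylmethyl borate 25 (not isolated)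
Conditions: CH2Cl2, n-BuLi, THF, −100 °C; 20; ZnCl2 (1 equiv), −100 °C to rt; then 22 (3 equiv, the excess covers what ZnCl2 binds), −78 °C to rt
Reagents that add atoms: dichloromethane, ClCCl
Why: (Dichloromethyl)lithium adds to the boron of 20 to give borate 23, and on warming ZnCl2 takes up the one chloride that the C2-symmetric (R,R)-diol leaves exposed while C4 shifts from boron to carbon anti to it, which forms C4–C5 and gives the (S)-chloride 24. Grignard reagent 22 then adds to boron (borate 25) and its CH2 carbon shifts to C5 with inversion and loss of chloride, which forms C5–C6 and leaves boron on C5 ready for the next insertion. The closest known reaction type is the Matteson homologation of chiral-diol boronic esters followed by Grignard displacement of the α-chloride. The step is acyclic, since the oxane is closed only in step 19. The one new stereocentre, C5, is fixed by the diol on boron through two stereospecific 1,2-metallate shifts, and the remote centres C2 and C3 have no say. The step needs boron to be the only site that takes up the two carbanions and needs 24 to hold its configuration: the silyl ethers and the styrene are inert at these temperatures, the hindered Si–OiPr bond tolerates Grignard reagents as the existence of 22 shows, ZnCl2 binds the free chloride that would epimerise 24, and carrying C6 as C–Si instead of C–O removes the β-elimination open to a β-alkoxy boronate.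

Step 12
Reactants: 27 4-bromophenol
Product: 28 (4-bromophenoxy)triisopropylsilane
Conditions: TIPSCl, imidazole, DMF, rt
Reagents that add atoms: chlorotriisopropylsilane, CC(C)[Si](Cl)(C(C)C)C(C)C
Why: Routine phenol silylation as in step 1 masks the proton that would destroy the Grignard reagent.

Step 13
Reactants: 28 (4-bromophenoxy)triisopropylsilane
Product: 29 4-(triisopropylsilyloxy)phenylmagnesium bromide
Conditions: Mg turnings, THF, 45 °C
Reagents that add atoms: magnesium, [Mg]
Why: Grignard formation from an aryl bromide, the aryl silyl ether being inert to magnesium and to the reagent formed.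

Step 14
Reactants: 26 C5 boronic ester; 29 4-(triisopropylsilyloxy)phenylmagnesium bromide
Product: 33 C7 boronic ester (C2-R,C3-S,C5-S,C7-R), via dichloromethyl borate 30 (not isolated), via (S)-α-chloro boronic ester 31 (not isolated), via aryl borate 32 (not isolated)
Conditions: CH2Cl2, n-BuLi, THF, −100 °C; 26; ZnCl2 (1 equiv), −100 °C to rt; then 29 (3 equiv), −78 °C to rt
Reagents that add atoms: dichloromethane, ClCCl
Why: Second Matteson homologation, in which C5 migrates from boron to the carbenoid carbon with retention while the same (R,R)-diol again selects the departing chloride to give (S)-31, and aryl transfer within 32 with inversion fixes C7, so that one director sets both C5 and C7.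

Step 15
Reactants: 33 C7 boronic ester
Product: 34 C6,C7-diol (C2-R,C3-S,C5-R,C7-R)
Conditions: 30% H2O2, KHCO3, THF/MeOH, rt to 40 °C
Reagents that add atoms: hydrogen peroxide, OO
Why: Peroxide oxidation of the C7–B bond and fluoride-free Tamao oxidation of the C6–Si(OiPr) bond in one operation, both carbon-to-oxygen shifts running with retention so that C7 keeps its arrangement, while leaving out fluoride should spare the four silyl ethers.

Step 16
Reactants: 34 C6,C7-diol
Product: 35 C6 tosylate with free C7 hydroxyl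
Conditions: TsCl (1.1 equiv), Et3N, cat. DMAP, CH2Cl2, 0 °C
Reagents that add atoms: 4-toluenesulfonyl chloride, Cc1ccc(S(=O)(=O)Cl)cc1
Why: Selective sulfonylation of a primary alcohol, the secondary benzylic C7 hydroxyl next to the branched C5 reacting far more slowly with the bulky sulfonyl chloride.

Step 17
Reactants: 35 C6 tosylate with free C7 hydroxyl
Product: 36 C6 tosylate C7 tert-butyldimethylsilyl ether
Conditions: TBSOTf, 2,6-lutidine, CH2Cl2, −78 to 0 °C
Reagents that add atoms: tert-butyldimethylsilyl triflate, CC(C)(C)[Si](C)(C)OS(=O)(=O)C(F)(F)F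
Why: Silylation of C7–OH removes the 1,3-hydroxy sulfonate motif, which under the base of step 19 could close to an oxetane or undergo Grob-type fragmentation.

Step 18
Reactants: 36 C6 tosylate C7 tert-butyldimethylsilyl ether
Product: 37 C2 alcohol C6 tosylate
Conditions: PPTS (0.2 equiv), MeOH/CH2Cl2, 0 °C
Reagents that add atoms: none
Why: Acid-catalysed methanolysis sorts silyl ethers by size and type, the secondary alkyl triethylsilyl ether falling much faster than the alkyl tert-butyldimethylsilyl or the aryl triisopropylsilyl ethers, and so weak an acid at 0 °C should not ionise the benzylic C–O bonds.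

Step 19
Reactants: 37 C2 alcohol C6 tosylate
Product: 39 tetrasilylated oxane (2R,3S,5R,C7-R), via sodium alkoxide 38 (not isolated)
Conditions: NaH, THF, 0 to 40 °C
Reagents that add atoms: none
Why: Intramolecular Williamson etherification, a 6-exo-tet SN2 attack of the C2 alkoxide on the primary C6, in which no stereocentre takes part, so the all-cis 2,3,5 array with its axial C2 aryl group is carried over intact, and in which neither phenoxide nor fluoride is present to compete for the tosylate.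

Step 20
Reactants: 39 tetrasilylated oxane
Product: 40 CNP0182155.1
Conditions: TBAF, AcOH (1:1), THF, 0 °C to rt
Reagents that add atoms: none
Why: Fluoride desilylation of three aryl and one alkyl silyl ether, buffered with acetic acid so that the phenols stay protonated and no p-quinone methide can form by loss of the benzylic oxygen at C2 or C7.

**Compound list**
1 | 4-iodophenol | Oc1ccc(I)cc1 | starting material
2 | (4-iodophenoxy)triisopropylsilane | CC(C)[Si](C(C)C)(C(C)C)Oc1ccc(I)cc1 | intermediate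
3 | pent-4-enoic acid | C=CCCC(=O)O | starting material
4 | (E)-5-[4-(triisopropylsilyloxy)phenyl]pent-4-enoic acid | CC(C)[Si](C(C)C)(C(C)C)Oc1ccc(/C=C/CCC(=O)O)cc1 | intermediate
5 | (R)-4-benzyloxazolidin-2-one | O=C1N[C@H](Cc2ccccc2)CO1 | starting material
6 | mixed anhydride of 4 and pivalic acid | CC(C)[Si](C(C)C)(C(C)C)Oc1ccc(/C=C/CCC(=O)OC(=O)C(C)(C)C)cc1 | intermediate
7 | (R)-4-benzyl-3-{(E)-5-[4-(triisopropylsilyloxy)phenyl]pent-4-enoyl}oxazolidin-2-one | CC(C)[Si](C(C)C)(C(C)C)Oc1ccc(/C=C/CCC(=O)N2[C@H](Cc3ccccc3)COC2=O)cc1 | intermediate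
8 | 4-hydroxybenzaldehyde | O=Cc1ccc(O)cc1 | starting material
9 | 4-(triisopropylsilyloxy)benzaldehyde | CC(C)[Si](C(C)C)(C(C)C)Oc1ccc(C=O)cc1 | intermediate
10 | (Z)-dibutylboron enolate of 7 | CCCCB(CCCC)O/C(=C\C/C=C/c1ccc(O[Si](C(C)C)(C(C)C)C(C)C)cc1)N1[C@H](Cc2ccccc2)COC1=O | intermediate
11 | dibutylboron aldolate (C2–O–BBu2) of 12 | CC(C)[Si](C(C)C)(C(C)C)Oc1ccc(/C=C/C[C@@H](C(=O)N2[C@H](Cc3ccccc3)COC2=O)[C@@H](OB(CCCC)CCCC)c2ccc(O[Si](C(C)C)(C(C)C)C(C)C)cc2)cc1 | intermediate
12 | (R)-4-benzyl-3-[(2R,4E)-2-{(R)-hydroxy[4-(triisopropylsilyloxy)phenyl]methyl}-5-[4-(triisopropylsilyloxy)phenyl]pent-4-enoyl]oxazolidin-2-one | CC(C)[Si](C(C)C)(C(C)C)Oc1ccc(/C=C/C[C@@H](C(=O)N2[C@H](Cc3ccccc3)COC2=O)[C@@H](O)c2ccc(O[Si](C(C)C)(C(C)C)C(C)C)cc2)cc1 | intermediate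
13 | C2 triethylsilyl ether of 12 (C2-R,C3-R) | CC(C)[Si](C(C)C)(C(C)C)Oc1ccc(/C=C/C[C@@H](C(=O)N2[C@H](Cc3ccccc3)COC2=O)[C@@H](O[Si](CC)(CC)CC)c2ccc(O[Si](C(C)C)(C(C)C)C(C)C)cc2)cc1 | intermediate
14 | (2S,4E)-2-{(R)-[4-(triisopropylsilyloxy)phenyl](triethylsilyloxy)methyl}-5-[4-(triisopropylsilyloxy)phenyl]pent-4-en-1-ol | CC(C)[Si](C(C)C)(C(C)C)Oc1ccc(/C=C/C[C@@H](CO)[C@@H](O[Si](CC)(CC)CC)c2ccc(O[Si](C(C)C)(C(C)C)C(C)C)cc2)cc1 | intermediate
15 | {[(1R,2R,4E)-2-(iodomethyl)-1,5-bis[4-(triisopropylsilyloxy)phenyl]pent-4-enyl]oxy}triethylsilane | CC(C)[Si](C(C)C)(C(C)C)Oc1ccc(/C=C/C[C@@H](CI)[C@@H](O[Si](CC)(CC)CC)c2ccc(O[Si](C(C)C)(C(C)C)C(C)C)cc2)cc1 | intermediate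
16 | (1R,2R)-1,2-dicyclohexylethane-1,2-diol | O[C@H](C1CCCCC1)[C@H](O)C1CCCCC1 | starting material
17 | primary C4 alkyllithium from 15 | CC(C)[Si](C(C)C)(C(C)C)Oc1ccc(/C=C/C[C@@H](C[Li])[C@@H](O[Si](CC)(CC)CC)c2ccc(O[Si](C(C)C)(C(C)C)C(C)C)cc2)cc1 | intermediate
18 | lithium (C4-alkyl)triisopropoxyborate | [Li+].CC(C)[Si](C(C)C)(C(C)C)Oc1ccc(/C=C/C[C@@H](C[B-](OC(C)C)(OC(C)C)OC(C)C)[C@@H](O[Si](CC)(CC)CC)c2ccc(O[Si](C(C)C)(C(C)C)C(C)C)cc2)cc1 | intermediate
19 | C4 boronic acid | CC(C)[Si](C(C)C)(C(C)C)Oc1ccc(/C=C/C[C@@H](CB(O)O)[C@@H](O[Si](CC)(CC)CC)c2ccc(O[Si](C(C)C)(C(C)C)C(C)C)cc2)cc1 | intermediate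
20 | (4R,5R)-4,5-dicyclohexyl-2-[(2R,4E)-2-{(R)-[4-(triisopropylsilyloxy)phenyl](triethylsilyloxy)methyl}-5-[4-(triisopropylsilyloxy)phenyl]pent-4-enyl]-1,3,2-dioxaborolane (C4 boronic ester) | CC(C)[Si](C(C)C)(C(C)C)Oc1ccc(/C=C/C[C@@H](CB2O[C@H](C3CCCCC3)[C@@H](C3CCCCC3)O2)[C@@H](O[Si](CC)(CC)CC)c2ccc(O[Si](C(C)C)(C(C)C)C(C)C)cc2)cc1 | intermediate
21 | (chloromethyl)isopropoxydimethylsilane | CC(C)O[Si](C)(C)CCl | starting material
22 | (isopropoxydimethylsilyl)methylmagnesium chloride | CC(C)O[Si](C)(C)C[Mg]Cl | intermediate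
23 | lithium borate from 20 and LiCHCl2 (boron bears C4, CHCl2 and the diol) | [Li+].CC(C)[Si](C(C)C)(C(C)C)Oc1ccc(/C=C/C[C@@H](C[B-]2(C(Cl)Cl)O[C@H](C3CCCCC3)[C@@H](C3CCCCC3)O2)[C@@H](O[Si](CC)(CC)CC)c2ccc(O[Si](C(C)C)(C(C)C)C(C)C)cc2)cc1 | intermediate
24 | C5 α-chloro boronic ester: 20 with CHCl inserted between C4 and boron (C2-R,C3-S,C5-S) | CC(C)[Si](C(C)C)(C(C)C)Oc1ccc(/C=C/C[C@H]([C@@H](O[Si](CC)(CC)CC)c2ccc(O[Si](C(C)C)(C(C)C)C(C)C)cc2)C[C@H](B2O[C@H](C3CCCCC3)[C@@H](C3CCCCC3)O2)Cl)cc1 | intermediate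
25 | chloromagnesium borate from 24 and 22 (boron bears C5, CH2SiMe2OiPr and the diol) | Cl[Mg+].CC(C)[Si](C(C)C)(C(C)C)Oc1ccc(/C=C/C[C@H]([C@@H](O[Si](CC)(CC)CC)c2ccc(O[Si](C(C)C)(C(C)C)C(C)C)cc2)C[C@H]([B-]2(C[Si](C)(C)OC(C)C)O[C@H](C3CCCCC3)[C@@H](C3CCCCC3)O2)Cl)cc1 | intermediate
26 | C5 boronic ester: (R,R)-dicyclohexylethanediol ester with boron on C5, which also bears C4 and the C6 CH2SiMe2(OiPr) group (C2-R,C3-R,C5-R) | CC(C)[Si](C(C)C)(C(C)C)Oc1ccc(/C=C/C[C@H]([C@@H](O[Si](CC)(CC)CC)c2ccc(O[Si](C(C)C)(C(C)C)C(C)C)cc2)C[C@@H](B2O[C@H](C3CCCCC3)[C@@H](C3CCCCC3)O2)C[Si](C)(C)OC(C)C)cc1 | intermediate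
27 | 4-bromophenol | Oc1ccc(Br)cc1 | starting material
28 | (4-bromophenoxy)triisopropylsilane | CC(C)[Si](C(C)C)(C(C)C)Oc1ccc(Br)cc1 | intermediate
29 | 4-(triisopropylsilyloxy)phenylmagnesium bromide | CC(C)[Si](C(C)C)(C(C)C)Oc1ccc([Mg]Br)cc1 | intermediate
30 | lithium borate from 26 and LiCHCl2 | [Li+].CC(C)[Si](C(C)C)(C(C)C)Oc1ccc(/C=C/C[C@H]([C@@H](O[Si](CC)(CC)CC)c2ccc(O[Si](C(C)C)(C(C)C)C(C)C)cc2)C[C@@H]([B-]2(C(Cl)Cl)O[C@H](C3CCCCC3)[C@@H](C3CCCCC3)O2)C[Si](C)(C)OC(C)C)cc1 | intermediate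
31 | C7 α-chloro boronic ester: 26 with CHCl inserted between C5 and boron (C2-R,C3-S,C5-R,C7-S) | CC(C)[Si](C(C)C)(C(C)C)Oc1ccc(/C=C/C[C@H]([C@@H](O[Si](CC)(CC)CC)c2ccc(O[Si](C(C)C)(C(C)C)C(C)C)cc2)C[C@@H]([C@H](B2O[C@H](C3CCCCC3)[C@@H](C3CCCCC3)O2)Cl)C[Si](C)(C)OC(C)C)cc1 | intermediate
32 | bromomagnesium borate from 31 and 29 (boron bears C7, the aryl group and the diol) | Br[Mg+].CC(C)[Si](C(C)C)(C(C)C)Oc1ccc(/C=C/C[C@H]([C@@H](O[Si](CC)(CC)CC)c2ccc(O[Si](C(C)C)(C(C)C)C(C)C)cc2)C[C@@H]([C@H]([B-]2(c3ccc(O[Si](C(C)C)(C(C)C)C(C)C)cc3)O[C@H](C3CCCCC3)[C@@H](C3CCCCC3)O2)Cl)C[Si](C)(C)OC(C)C)cc1 | intermediate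
33 | C7 boronic ester: boron and the third aryl group on C7, C6 still CH2SiMe2(OiPr) (C2-R,C3-S,C5-S,C7-R) | CC(C)[Si](C(C)C)(C(C)C)Oc1ccc(/C=C/C[C@H]([C@@H](O[Si](CC)(CC)CC)c2ccc(O[Si](C(C)C)(C(C)C)C(C)C)cc2)C[C@@H]([C@@H](B2O[C@H](C3CCCCC3)[C@@H](C3CCCCC3)O2)c2ccc(O[Si](C(C)C)(C(C)C)C(C)C)cc2)C[Si](C)(C)OC(C)C)cc1 | intermediate
34 | open-chain diol with C6–OH (primary) and C7–OH (benzylic), C2–OTES, three aryl OTIPS (C2-R,C3-S,C5-R,C7-R) | CC(C)[Si](C(C)C)(C(C)C)Oc1ccc(/C=C/C[C@H]([C@@H](O[Si](CC)(CC)CC)c2ccc(O[Si](C(C)C)(C(C)C)C(C)C)cc2)C[C@@H]([C@@H](O)c2ccc(O[Si](C(C)C)(C(C)C)C(C)C)cc2)CO)cc1 | intermediate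
35 | C6 4-toluenesulfonate of 34, C7–OH free | CC(C)[Si](C(C)C)(C(C)C)Oc1ccc(/C=C/C[C@H]([C@@H](O[Si](CC)(CC)CC)c2ccc(O[Si](C(C)C)(C(C)C)C(C)C)cc2)C[C@@H]([C@@H](O)c2ccc(O[Si](C(C)C)(C(C)C)C(C)C)cc2)COS(=O)(=O)c2ccc(C)cc2)cc1 | intermediate
36 | C7 tert-butyldimethylsilyl ether of 35 | CC(C)[Si](C(C)C)(C(C)C)Oc1ccc(/C=C/C[C@H]([C@@H](O[Si](CC)(CC)CC)c2ccc(O[Si](C(C)C)(C(C)C)C(C)C)cc2)C[C@@H]([C@@H](O[Si](C)(C)C(C)(C)C)c2ccc(O[Si](C(C)C)(C(C)C)C(C)C)cc2)COS(=O)(=O)c2ccc(C)cc2)cc1 | intermediate
37 | 36 with the C2 triethylsilyl group removed (C2–OH, C6–OTs, C7–OTBS) | CC(C)[Si](C(C)C)(C(C)C)Oc1ccc(/C=C/C[C@H]([C@@H](O)c2ccc(O[Si](C(C)C)(C(C)C)C(C)C)cc2)C[C@@H]([C@@H](O[Si](C)(C)C(C)(C)C)c2ccc(O[Si](C(C)C)(C(C)C)C(C)C)cc2)COS(=O)(=O)c2ccc(C)cc2)cc1 | intermediate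
38 | sodium C2 alkoxide of 37 | [Na+].CC(C)[Si](C(C)C)(C(C)C)Oc1ccc(/C=C/C[C@H]([C@@H]([O-])c2ccc(O[Si](C(C)C)(C(C)C)C(C)C)cc2)C[C@@H]([C@@H](O[Si](C)(C)C(C)(C)C)c2ccc(O[Si](C(C)C)(C(C)C)C(C)C)cc2)COS(=O)(=O)c2ccc(C)cc2)cc1 | intermediate
39 | (2R,3S,5R)-oxane with three aryl OTIPS groups and (R)-C7–OTBS | CC(C)[Si](C(C)C)(C(C)C)Oc1ccc(/C=C/C[C@H]2C[C@@H]([C@@H](O[Si](C)(C)C(C)(C)C)c3ccc(O[Si](C(C)C)(C(C)C)C(C)C)cc3)CO[C@H]2c2ccc(O[Si](C(C)C)(C(C)C)C(C)C)cc2)cc1 | intermediate
40 | 4-[(2R,3S,5R)-5-[(R)-hydroxy(4-hydroxyphenyl)methyl]-3-[(E)-3-(4-hydroxyphenyl)prop-2-enyl]oxan-2-yl]phenol (CNP0182155.1) | Oc1ccc(/C=C/C[C@H]2C[C@@H]([C@@H](O)c3ccc(O)cc3)CO[C@H]2c2ccc(O)cc2)cc1 | target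

**Step count.** Total: 20 steps. Longest linear sequence: 16 steps (1, 2, 3, 5–9, 11, 14–20).

**Steps most likely to fail**

Step 11.
- The shift of the bulky alkoxysilylmethyl group from boron to C5 may be slow.
- Migration of a ring oxygen, chloride-induced epimerisation at C5 and hydrolysis at the Si–O bond during handling could then take over.
- The fallback changes the mask of the C6 hydroxyl from an alkoxysilane to a hydrosilane. It sets out from 20 (taken to 24 as before) and comes back at 34.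
- (Chloromethyl)dimethylsilane and Mg in THF give (dimethylsilyl)methylmagnesium chloride F1, which is smaller and has no Si–O bond.
- With 24 it should give the C5 boronic ester bearing CH2SiMe2H F2, which tolerates chromatography.
- LiCHCl2 and ZnCl2 then give the C7 α-chloro boronic ester F3, and 29 gives the C7 boronic ester F4. The silicon group is thus also kept out of reach of the reagents of step 14.
- Basic peroxide (30% H2O2, K2CO3, THF/MeOH, 40 °C) should first solvolyse Si–H to Si–O with loss of hydrogen and then oxidise C–B and C–Si to 34.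

Step 15.
- Hydroperoxide or methoxide may strip the phenolic silyl groups, or the C6–Si cleavage may stall in the absence of fluoride.
- The fallback changes the protecting-group plan. It sets out from 33 and comes back at 34.
- The oxidation is run with fluoride (KF, KHCO3, 30% H2O2, THF/MeOH, 0 °C to rt), accepting the loss of the three aryl silyl ethers. The hindered secondary triethylsilyl ether should stay, giving the triphenol diol F5.
- Only the aryl ethers are then restored through the tris-phenoxide (NaH, 3 equiv, THF, 0 °C; TIPSCl, 3 equiv). The neutral primary and secondary alcohols are far less nucleophilic than phenoxide.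

Step 9.
- In the alkyllithium the triethylsilyl group may migrate from oxygen to C4. Addition of t-BuLi to the styrene or proton transfer from the allylic position may also intervene.
- The fallback replaces the carbanion by a radical. It sets out from 15 and comes back at 19.
- Irradiation of 15 with bis(catecholato)diboron in DMF under blue light runs as a radical chain. The primary C4 radical should be borylated faster than it can add to the styrene, giving the catechol boronic ester F6.
- Aqueous work-up hydrolyses F6 to 19, which is esterified with 16 as in step 9.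

**Further compounds**
F1 | step 11 | (dimethylsilyl)methylmagnesium chloride | C[SiH](C)C[Mg]Cl
F2 | step 11 | C5 boronic ester bearing CH2SiMe2H (C2-R,C3-R,C5-R) | CC(C)[Si](C(C)C)(C(C)C)Oc1ccc(/C=C/C[C@H]([C@@H](O[Si](CC)(CC)CC)c2ccc(O[Si](C(C)C)(C(C)C)C(C)C)cc2)C[C@@H](B2O[C@H](C3CCCCC3)[C@@H](C3CCCCC3)O2)C[SiH](C)C)cc1
F3 | step 11 | C7 α-chloro boronic ester bearing CH2SiMe2H (C2-R,C3-S,C5-R,C7-S) | CC(C)[Si](C(C)C)(C(C)C)Oc1ccc(/C=C/C[C@H]([C@@H](O[Si](CC)(CC)CC)c2ccc(O[Si](C(C)C)(C(C)C)C(C)C)cc2)C[C@@H]([C@H](B2O[C@H](C3CCCCC3)[C@@H](C3CCCCC3)O2)Cl)C[SiH](C)C)cc1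
F4 | step 11 | C7 boronic ester bearing CH2SiMe2H (C2-R,C3-S,C5-S,C7-R) | CC(C)[Si](C(C)C)(C(C)C)Oc1ccc(/C=C/C[C@H]([C@@H](O[Si](CC)(CC)CC)c2ccc(O[Si](C(C)C)(C(C)C)C(C)C)cc2)C[C@@H]([C@@H](B2O[C@H](C3CCCCC3)[C@@H](C3CCCCC3)O2)c2ccc(O[Si](C(C)C)(C(C)C)C(C)C)cc2)C[SiH](C)C)cc1
F5 | step 15 | triphenol diol with C2–OTES kept (C2-R,C3-S,C5-R,C7-R) | Oc1ccc(/C=C/C[C@H]([C@@H](O[Si](CC)(CC)CC)c2ccc(O)cc2)C[C@@H]([C@@H](O)c2ccc(O)cc2)CO)cc1
F6 | step 9 | C4 catechol boronic ester (C2-R,C3-R) | CC(C)[Si](C(C)C)(C(C)C)Oc1ccc(/C=C/C[C@@H](CB2Oc3ccccc3O2)[C@@H](O[Si](CC)(CC)CC)c2ccc(O[Si](C(C)C)(C(C)C)C(C)C)cc2)cc1
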